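**Plan**
- Retrosynthesis: the O1–C2 bond of the pyranone (ring C) is opened to a 2-benzyloxy-1,3-diketone, then both bonds to C4 (C4a–C4 and C4–C3) are cut in one operation.
- Enabling feature: C4 is a lone carbonyl carbon between C4a of ring A and the oxygen-bearing C3, and C4a sits between two equivalent oxygenated carbons (C5, C8a) of a ring A that is symmetrical before ring C exists. C4 can therefore be supplied as carbon monoxide between an aryl iodide and a ketone enolate.
- Forward, fragments: the ring A iodide comes from phloroglucinol (MOM protection, two metalation–methylations, metalation–iodination). The ring B α-benzyloxy ketone comes from methyl 3,5-dihydroxy-4-methoxybenzoate (benzylation, saponification, diazoketone, O–H insertion).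
- Forward, assembly: iodide, CO and enolate give the open chain ring A–C4–C3–C2–ring B. Methanolic HCl then removes the MOM groups and closes ring C, the only ring made in the route, and hydrogenolysis frees the last three hydroxyls.
- Stereochemistry: the target is achiral. The one stereocentre of the diketone is racemic, enolisable and erased when ring C aromatises.

Key step: step 9

Remark: diketones 19 and 20 are drawn as diketo tautomers; they should exist largely as chelated enols, which has no consequence for the route.

**Route**

Step 1
Reactants: 1 phloroglucinol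
Product: 2 1,3,5-tris(methoxymethoxy)benzene
Conditions: MOMCl (4 equiv), i-Pr2NEt (5 equiv), DMF, 0 °C to rt
Reagents that add atoms: chloromethyl methyl ether COCCl
Why: Threefold O-alkylation of the phenol by the hard, very reactive α-chloro ether with an amine base (Williamson-type acetal formation) should give the known tris-MOM ether with little C-alkylation.

Step 2
Reactants: 2 1,3,5-tris(methoxymethoxy)benzene
Product: 4 1,3,5-tris(methoxymethoxy)-2-methylbenzene, via aryllithium 3 (not isolated)
Conditions: n-BuLi (1.1 equiv), TMEDA, THF, 0 °C; then MeI, −78 °C to rt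
Reagents that add atoms: iodomethane CI
Why: Directed ortho-metalation removes a ring hydrogen lying between two OMOM groups (all three sites are equivalent) and the aryllithium is methylated by SN2 attack on iodomethane.

Step 3
Reactants: 4 1,3,5-tris(methoxymethoxy)-2-methylbenzene
Product: 6 1,3,5-tris(methoxymethoxy)-2,4-dimethylbenzene, via aryllithium 5 (not isolated)
Conditions: n-BuLi (1.1 equiv), TMEDA, THF, 0 °C; then MeI, −78 °C to rt
Reagents that add atoms: iodomethane CI
Why: The two remaining ring hydrogens are equivalent and each still sits between two OMOM groups, so a second directed ortho-metalation and methylation should give a single dimethyl compound, ring metalation by n-BuLi being faster than lateral metalation of the methyl group.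

Step 4
Reactants: 6 1,3,5-tris(methoxymethoxy)-2,4-dimethylbenzene
Product: 8 2-iodo-1,3,5-tris(methoxymethoxy)-4,6-dimethylbenzene, via aryllithium 7 (not isolated)
Conditions: n-BuLi (1.2 equiv), TMEDA, THF, 0 °C; then I2, −78 °C to rt
Reagents that add atoms: iodine II
Why: The only ring hydrogen left, again flanked by two OMOM groups, is removed by directed ortho-metalation and the aryllithium is quenched with iodine, so the substrate fixes the regiochemistry.

Step 5
Reactants: 9 methyl 3,5-dihydroxy-4-methoxybenzoate
Product: 10 methyl 3,5-bis(benzyloxy)-4-methoxybenzoate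
Conditions: BnBr (2.4 equiv), K2CO3 (3 equiv), DMF, 60 °C
Reagents that add atoms: benzyl bromide BrCc1ccccc1
Why: Williamson etherification of both phenols with a benzylic halide and carbonate base is routine and leaves the methyl ester and methyl ether untouched.

Step 6
Reactants: 10 methyl 3,5-bis(benzyloxy)-4-methoxybenzoate
Product: 12 3,5-bis(benzyloxy)-4-methoxybenzoic acid, via sodium carboxylate 11 (not isolated)
Conditions: NaOH (aq. 2 M, 3 equiv), THF/MeOH, 60 °C; then HCl (aq.) to pH 2
Reagents that add atoms: sodium hydroxide [Na+].[OH-]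
Why: Saponification of the unhindered methyl ester by acyl–oxygen cleavage, then acidification, should give the acid while the benzyl and methyl ethers are inert to base.

Step 7
Reactants: 12 3,5-bis(benzyloxy)-4-methoxybenzoic acid
Product: 14 1-[3,5-bis(benzyloxy)-4-methoxyphenyl]-2-diazoethan-1-one, via acid chloride 13 (not isolated)
Conditions: (COCl)2 (1.5 equiv), DMF (cat.), CH2Cl2, 0 °C to rt, concentrate; then CH2N2 (3 equiv, Et2O solution), THF, 0 °C
Reagents that add atoms: diazomethane C=[N+]=[N-]
Why: Acid chloride formation and C-acylation of diazomethane (the first stage of the Arndt–Eistert sequence) should give the diazoketone, with excess diazomethane consuming the HCl and no ketene pathway open to an aroyl chloride.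

Step 8
Reactants: 14 1-[3,5-bis(benzyloxy)-4-methoxyphenyl]-2-diazoethan-1-one
Product: 15 2-(benzyloxy)-1-[3,5-bis(benzyloxy)-4-methoxyphenyl]ethan-1-one
Conditions: BnOH (5 equiv), Rh2(OAc)4 (1 mol %), CH2Cl2, rt, slow addition of 14
Reagents that add atoms: benzyl alcohol OCc1ccccc1
Why: Dirhodium-carbenoid O–H insertion of an α-diazoketone into an alcohol is a standard route to α-alkoxy ketones, and slow addition into excess benzyl alcohol should suppress carbene dimerisation.

Step 9
Reactants: 8 2-iodo-1,3,5-tris(methoxymethoxy)-4,6-dimethylbenzene, 15 2-(benzyloxy)-1-[3,5-bis(benzyloxy)-4-methoxyphenyl]ethan-1-one, 16 carbon monoxide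
Product: 19 2-(benzyloxy)-1-[3,5-bis(benzyloxy)-4-methoxyphenyl]-3-[2,4,6-tris(methoxymethoxy)-3,5-dimethylphenyl]propane-1,3-dione, via sodium enolate 17 (not isolated), via sodium diketonate 18 (not isolated)
Conditions: 15 (2 equiv), NaN(SiMe3)2 (2 equiv), THF, −78 to 0 °C; then 8 (1 equiv), Pd(OAc)2 (5 mol %), Xantphos (6 mol %), CO (3 bar), THF, 65 °C; AcOH quench
Reagents that add atoms: none
Why: Zerovalent palladium, formed in the flask from Pd(OAc)2 and Xantphos, adds oxidatively to the C–I bond of 8, CO inserts to give an aroyl complex of divalent palladium, enolate 17 displaces iodide at the metal and C–C reductive elimination releases the diketone, which the second equivalent of 17 deprotonates to 18 (that equivalent of 15 is recovered). The closest known reaction type is the palladium-catalysed carbonylative α-arylation of ketones with aryl iodides to give 1,3-diketones. No ring is closed, and the single stereocentre formed (C2 of the diketone) is enolisable and disappears when ring C aromatises, so it needs no control. Carbonylation must precede coupling: the two ortho OMOM groups of 8 slow direct arylation of the enolate at the crowded aryl–palladium bond, CO insertion relieves that crowding, and the wide bite angle of Xantphos under 3 bar CO favours the aroyl complex. C-acylation must win over O-acylation: the sodium enolate, held in the Z geometry by chelation through the α-benzyloxy oxygen, and reductive elimination from a carbon-bound palladium enolate should secure this, and the stable diketonate 18 drains the product. MOM acetals and benzyl ethers are inert to the amide base and to zerovalent palladium.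

Step 10
Reactants: 19 2-(benzyloxy)-1-[3,5-bis(benzyloxy)-4-methoxyphenyl]-3-[2,4,6-tris(methoxymethoxy)-3,5-dimethylphenyl]propane-1,3-dione
Product: 22 3-(benzyloxy)-2-[3,5-bis(benzyloxy)-4-methoxyphenyl]-5,7-dihydroxy-6,8-dimethyl-4H-chromen-4-one, via triol diketone 20 (not isolated), via hemiketal 21 (not isolated)
Conditions: HCl (3 M in MeOH), THF, 55 °C
Reagents that add atoms: none
Why: Acid-catalysed acetal exchange with methanol removes the three MOM groups, either of the two equivalent ortho hydroxyls of symmetrical ring A adds to the ring B carbonyl (6-exo-trig hemiketalisation) and loss of water gives the aromatic γ-pyrone, which is the classical cyclodehydration of 2-hydroxyaryl 1,3-diketones to flavones; benzyl ethers tolerate methanolic HCl and the symmetry of ring A makes any ring-opening and reclosure degenerate.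

Step 11
Reactants: 22 3-(benzyloxy)-2-[3,5-bis(benzyloxy)-4-methoxyphenyl]-5,7-dihydroxy-6,8-dimethyl-4H-chromen-4-one
Product: 23 6,8-di-C-methylmyricetin 4'-methyl ether (2-(3,5-dihydroxy-4-methoxyphenyl)-3,5,7-trihydroxy-6,8-dimethyl-4H-chromen-4-one)
Conditions: H2 (1 atm), 10% Pd/C, THF/MeOH, rt
Reagents that add atoms: none
Why: Hydrogenolysis of the three benzyl ethers at atmospheric pressure is the standard last step for polyhydroxyflavonols and should leave the methyl ether, the C-methyl groups and the C2–C3 double bond of the chromone intact.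

**Compound list**

1 | phloroglucinol | Oc1cc(O)cc(O)c1 | starting material
2 | 1,3,5-tris(methoxymethoxy)benzene | COCOc1cc(OCOC)cc(OCOC)c1 | intermediate
3 | [2,4,6-tris(methoxymethoxy)phenyl]lithium | [Li]c1c(OCOC)cc(OCOC)cc1OCOC | intermediate
4 | 1,3,5-tris(methoxymethoxy)-2-methylbenzene | COCOc1cc(OCOC)c(C)c(OCOC)c1 | intermediate
5 | [2,4,6-tris(methoxymethoxy)-3-methylphenyl]lithium | [Li]c1c(OCOC)cc(OCOC)c(C)c1OCOC | intermediate
6 | 1,3,5-tris(methoxymethoxy)-2,4-dimethylbenzene | COCOc1cc(OCOC)c(C)c(OCOC)c1C | intermediate
7 | [2,4,6-tris(methoxymethoxy)-3,5-dimethylphenyl]lithium | [Li]c1c(OCOC)c(C)c(OCOC)c(C)c1OCOC | intermediate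
8 | 2-iodo-1,3,5-tris(methoxymethoxy)-4,6-dimethylbenzene | COCOc1c(C)c(OCOC)c(C)c(OCOC)c1I | intermediate
9 | methyl 3,5-dihydroxy-4-methoxybenzoate | COC(=O)c1cc(O)c(OC)c(O)c1 | starting material
10 | methyl 3,5-bis(benzyloxy)-4-methoxybenzoate | COC(=O)c1cc(OCc2ccccc2)c(OC)c(OCc2ccccc2)c1 | intermediate
11 | sodium 3,5-bis(benzyloxy)-4-methoxybenzoate | [Na+].[O-]C(=O)c1cc(OCc2ccccc2)c(OC)c(OCc2ccccc2)c1 | intermediate
12 | 3,5-bis(benzyloxy)-4-methoxybenzoic acid | COc1c(OCc2ccccc2)cc(C(=O)O)cc1OCc1ccccc1 | intermediate
13 | 3,5-bis(benzyloxy)-4-methoxybenzoyl chloride | COc1c(OCc2ccccc2)cc(C(=O)Cl)cc1OCc1ccccc1 | intermediate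
14 | 1-[3,5-bis(benzyloxy)-4-methoxyphenyl]-2-diazoethan-1-one | COc1c(OCc2ccccc2)cc(C(=O)C=[N+]=[N-])cc1OCc1ccccc1 | intermediate
15 | 2-(benzyloxy)-1-[3,5-bis(benzyloxy)-4-methoxyphenyl]ethan-1-one | COc1c(OCc2ccccc2)cc(C(=O)COCc2ccccc2)cc1OCc1ccccc1 | intermediate
16 | carbon monoxide | [C-]#[O+] | starting material
17 | sodium (Z)-2-(benzyloxy)-1-[3,5-bis(benzyloxy)-4-methoxyphenyl]ethen-1-olate | [Na+].[O-]/C(=C\OCc1ccccc1)c1cc(OCc2ccccc2)c(OC)c(OCc2ccccc2)c1 | intermediate
18 | sodium 2-(benzyloxy)-1-[3,5-bis(benzyloxy)-4-methoxyphenyl]-3-oxo-3-[2,4,6-tris(methoxymethoxy)-3,5-dimethylphenyl]prop-1-en-1-olate (delocalised, one form drawn) | [Na+].[O-]C(=C(OCc1ccccc1)C(=O)c1c(OCOC)c(C)c(OCOC)c(C)c1OCOC)c1cc(OCc2ccccc2)c(OC)c(OCc2ccccc2)c1 | intermediate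
19 | 2-(benzyloxy)-1-[3,5-bis(benzyloxy)-4-methoxyphenyl]-3-[2,4,6-tris(methoxymethoxy)-3,5-dimethylphenyl]propane-1,3-dione (racemic, enolisable) | COCOc1c(C)c(OCOC)c(C)c(OCOC)c1C(=O)C(OCc1ccccc1)C(=O)c1cc(OCc2ccccc2)c(OC)c(OCc2ccccc2)c1 | intermediate
20 | 2-(benzyloxy)-1-[3,5-bis(benzyloxy)-4-methoxyphenyl]-3-(2,4,6-trihydroxy-3,5-dimethylphenyl)propane-1,3-dione (racemic, enolisable) | Cc1c(O)c(C)c(O)c(C(=O)C(OCc2ccccc2)C(=O)c2cc(OCc3ccccc3)c(OC)c(OCc3ccccc3)c2)c1O | intermediate
21 | 3-(benzyloxy)-2-[3,5-bis(benzyloxy)-4-methoxyphenyl]-2,5,7-trihydroxy-6,8-dimethyl-2,3-dihydro-4H-chromen-4-one (racemic, mixture of diastereomers) | O=C1c2c(O)c(C)c(O)c(C)c2OC(O)(c2cc(OCc3ccccc3)c(OC)c(OCc3ccccc3)c2)C1OCc1ccccc1 | intermediate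
22 | 3-(benzyloxy)-2-[3,5-bis(benzyloxy)-4-methoxyphenyl]-5,7-dihydroxy-6,8-dimethyl-4H-chromen-4-one | COc1c(OCc2ccccc2)cc(-c2oc3c(C)c(O)c(C)c(O)c3c(=O)c2OCc2ccccc2)cc1OCc1ccccc1 | intermediate
23 | 6,8-di-C-methylmyricetin 4'-methyl ether (achiral) | COc1c(O)cc(-c2oc3c(C)c(O)c(C)c(O)c3c(=O)c2O)cc1O | target

**Step count and risks**

Total step count: 11. Longest linear sequence: 7 steps (steps 1–4, 9, 10, 11; the ring B branch, steps 5–8 followed by 9–11, is equally long).

Steps most likely to fail:

1. Step 9. The two ortho OMOM groups and the electron-rich ring may slow oxidative addition and CO insertion, so that protodeiodination of 8 or capture of the aroyl–palladium by HN(SiMe3)2 competes. The crowded aroyl complex may also acylate the enolate on oxygen or fail to couple with so bulky a nucleophile. The fallback sets out from 8 and comes back at 19; it still uses CO 16 as C4 but makes the two bonds in separate operations. Palladium-catalysed aryloxycarbonylation of 8 with CO and pentafluorophenol, a small non-basic nucleophile (Pd(OAc)2, Xantphos, Et3N, toluene, 80 °C), should give pentafluorophenyl 2,4,6-tris(methoxymethoxy)-3,5-dimethylbenzoate F1. Crossed Claisen acylation of sodium enolate 17 (2 equiv, from 15 and NaN(SiMe3)2, THF, −78 °C to rt) with this active ester then gives diketonate 18 and, after AcOH quench, 19.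

2. Step 8. The rhodium carbenoid may dimerise, attack the benzyl arenes or insert into adventitious water instead of the benzyl alcohol O–H, and the diazoketone of step 7 may be lost on handling. The fallback sets out from 10 and comes back at 15, bypassing steps 6–8 and all carbenoid chemistry. Ester 10 is converted directly into 3,5-bis(benzyloxy)-N,4-dimethoxy-N-methylbenzamide F2 (MeNH(OMe)·HCl, i-PrMgCl, THF, −20 °C). This Weinreb amide is treated with (benzyloxy)methyllithium, generated by tin–lithium exchange from Bu3SnCH2OBn and n-BuLi in THF at −78 °C, and collapse of the chelated adduct on work-up gives 15.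

3. Step 4. Metalation at the last, most crowded ring position may be incomplete or may drift to the flanking methyl groups (lateral metalation), leaving material that is hard to separate from 8. The fallback sets out from 6 and comes back at 8. Electrophilic aromatic iodination with N-iodosuccinimide (MeCN, NaHCO3, rt) attacks the only free position of the strongly activated ring without any organolithium; no compound outside the list is made (F0).

Further compounds
F1 | step 9 | pentafluorophenyl 2,4,6-tris(methoxymethoxy)-3,5-dimethylbenzoate | COCOc1c(C)c(OCOC)c(C)c(OCOC)c1C(=O)Oc1c(F)c(F)c(F)c(F)c1F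
F2 | step 8 | 3,5-bis(benzyloxy)-N,4-dimethoxy-N-methylbenzamide | CON(C)C(=O)c1cc(OCc2ccccc2)c(OC)c(OCc2ccccc2)c1
F0 | step 4 | none | none
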